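**Plan**
1. Retrosynthesis: the phenol is unmasked last (MOM ether). The dihydrofuran ring is then cut at C2–C3 and at O1–C7a together. This gives O-MOM-syringaldehyde (its C=O becomes O1–C2) and a ring-A ethylarene carrying a chiral p-tolylsulfinyl group on C7a.
2. Enabling feature: in the dihydrobenzofuran, benzylic C3 and aryl C7a are 1,3-related through C3a (ortho on ring A). One sulfinyl group on C7a can therefore acidify and chelate C3, relay chirality to it, and then leave from C7a. The C5 propenyl group, para to C7a, helps to carry the charge of the σ-complex.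
3. Ring A is cut further at CH2–CH3 (lateral methylation), C5–propenyl (Suzuki–Miyaura), C7a–S (Andersen synthesis) and C7a–I (from the aniline).
4. Forward: ring A is dressed in four steps and the aldehyde is protected in one. The only ring formed, the dihydrofuran, arises in step 6, and deprotection ends the route.
5. Stereochemistry: sulfur comes from (−)-menthyl (S)-p-toluenesulfinate and sets C3 by 1,4-induction. C2 follows from trans-selective closure under reversible addition, backed by acid equilibration. The (E)-alkene comes from the (E)-alkenylboronate.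

Key step: step 6

Assumption: the sense of the 1,4-induction is taken from the lithium–sulfinyl chelate model, (S)-sulfur giving (3S). Should experiment show the opposite sense, the route would be run with the enantiomeric, equally available sulfinate.

**Step 1**
Reactants: 1 4-bromo-2-methoxy-6-methylaniline
Product: 3 5-bromo-2-iodo-1-methoxy-3-methylbenzene, via diazonium chloride 2 (not isolated)
Conditions: NaNO2, aq. HCl, MeCN, 0 °C; then KI, 0 °C → rt
Reagents that add atoms: potassium iodide, [K+].[I-]
Why: Sandmeyer-type diazotisation–iodination puts iodine on the carbon that carried nitrogen, so the pattern (I flanked by OMe and CH3, Br para) is fixed by the starting aniline.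

**Step 2**
Reactants: 3 5-bromo-2-iodo-1-methoxy-3-methylbenzene; 4 (1R,2S,5R)-menthyl (S)-p-toluenesulfinate
Product: 6 (S)-5-bromo-1-methoxy-3-methyl-2-(p-tolylsulfinyl)benzene, via arylmagnesium chloride 5 (not isolated)
Conditions: i-PrMgCl·LiCl, THF, −20 → 0 °C; then added to 4, THF/toluene, −40 °C → rt; aq. NH4Cl
Reagents that add atoms: none
Why: I/Mg exchange is much faster at C–I than at C–Br and is helped by the ortho methoxy group, and the Andersen sulfoxide synthesis displaces mentholate from sulfur with inversion, which sets the (S)-sulfoxide.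

**Step 3**
Reactants: 6 (S)-5-bromo-1-methoxy-3-methyl-2-(p-tolylsulfinyl)benzene; 7 (E)-prop-1-enylboronic acid pinacol ester
Product: 8 (S)-1-methoxy-3-methyl-5-[(E)-prop-1-enyl]-2-(p-tolylsulfinyl)benzene
Conditions: Pd(dppf)Cl2 (cat.), K2CO3, 1,4-dioxane/H2O, 80 °C
Reagents that add atoms: none
Why: Suzuki–Miyaura coupling at the only C–Br bond, para to the electron-withdrawing sulfinyl group, proceeds with retention of the (E)-alkenylboron geometry and leaves the configurationally stable sulfoxide untouched.

**Step 4**
Reactants: 8 (S)-1-methoxy-3-methyl-5-[(E)-prop-1-enyl]-2-(p-tolylsulfinyl)benzene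
Product: 10 (S)-1-ethyl-3-methoxy-5-[(E)-prop-1-enyl]-2-(p-tolylsulfinyl)benzene, via benzyllithium 9 (not isolated)
Conditions: LDA, THF, −78 °C; MeI, −78 °C
Reagents that add atoms: iodomethane, CI
Why: Lateral lithiation directed by the ortho sulfinyl oxygen followed by SN2 methylation is the standard homologation of o-sulfinyltoluenes and creates no carbon stereocentre.

**Step 5**
Reactants: 11 syringaldehyde (4-hydroxy-3,5-dimethoxybenzaldehyde)
Product: 12 3,5-dimethoxy-4-(methoxymethoxy)benzaldehyde
Conditions: MOMCl, i-Pr2NEt, CH2Cl2, 0 °C → rt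
Reagents that add atoms: chloromethyl methyl ether, COCCl
Why: O-alkylation of the acidic phenol gives an acetal that is inert to LDA, carbanions and alkoxides and keeps the aldehyde electrophilic by preventing phenoxide formation.

**Step 6**
Reactants: 10 (S)-1-ethyl-3-methoxy-5-[(E)-prop-1-enyl]-2-(p-tolylsulfinyl)benzene; 12 3,5-dimethoxy-4-(methoxymethoxy)benzaldehyde
Product: 15 (2S,3S)-2-[3,5-dimethoxy-4-(methoxymethoxy)phenyl]-7-methoxy-3-methyl-5-[(E)-prop-1-enyl]-2,3-dihydrobenzofuran, via benzyllithium chelate 13 (not isolated), via lithium alkoxide 14 (not isolated)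
Conditions: LDA, THF, −78 °C; 12, −78 °C; DMPU, −78 → 45 °C; aq. NH4Cl
Reagents that add atoms: none
Why: Proposed new method: LDA removes one benzylic proton of the ethyl group because the sulfinyl oxygen on the neighbouring ring carbon C7a binds lithium, and in the resulting six-membered C3–C3a–C7a–S–O–Li chelate 13 the methyl group turns away from sulfur and the p-tolyl group covers the face opposite to lithium, so the lithium-bound aldehyde 12 is delivered to one face of C3 and sets (3S) by 1,4-induction, a C–C bond formation known for o-sulfinylbenzyl carbanions and aromatic aldehydes. On warming with DMPU the alkoxide oxygen of 14 should add to the sulfinyl-bearing ipso carbon C7a (5-exo-trig with respect to C7a=C7 of ring A), the charge of the σ-complex being spread over C7, C3a and C5 and from C5 into the propenyl group, and loss of lithium p-toluenesulfenate restores the arene, so that C2–C3 and O1–C7a arise in one flask as a formal anionic (3+2) annulation of the C=O bond with the C3–C3a–C7a unit. The closest known reaction type is the tandem addition/intramolecular SNAr of the same carbanions with imines, which gives indolines with expulsion of the sulfinyl group from an otherwise unactivated ring; the new element is an alkoxide instead of an amide anion as ipso nucleophile, and an O–S sulfurane followed by ligand coupling would lead to the same product. C2 is controlled by the closure: the addition is reversible at the cyclisation temperature, the two carbinol epimers interconvert through 13 and 12, and the anti (1S,2S) epimer should close faster because syringyl and methyl end up trans on the new five-membered ring (Curtin–Hammett), with step 7 as thermodynamic safety net. The step needs site-selective deprotonation (ethyl CH2 against propenyl CH3, tolyl CH3 and ring C–H), which the chelating sulfinyl oxygen secures, and closure faster than decay of the regenerated carbanion, which the five-membered geometry and the good nucleofuge on C7a favour.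

**Step 7**
Reactants: 15 (2S,3S)-2-[3,5-dimethoxy-4-(methoxymethoxy)phenyl]-7-methoxy-3-methyl-5-[(E)-prop-1-enyl]-2,3-dihydrobenzofuran
Product: 16 odoratisol A
Conditions: 2 M aq. HCl, THF, 40 °C
Reagents that add atoms: none
Why: Acid hydrolysis of the phenolic MOM acetal frees the phenol, and any reversible ionisation of the C2–O1 bond para to the freed syringyl phenol can only funnel material to the more stable 2,3-trans isomer while C3 is not touched.

**Compound list**
1 | 4-bromo-2-methoxy-6-methylaniline | Nc1c(C)cc(Br)cc1OC | starting material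
2 | 4-bromo-2-methoxy-6-methylbenzenediazonium chloride | COc1cc(Br)cc(C)c1[N+]#N.[Cl-] | intermediate
3 | 5-bromo-2-iodo-1-methoxy-3-methylbenzene | COc1cc(Br)cc(C)c1I | intermediate
4 | (1R,2S,5R)-menthyl (S)-p-toluenesulfinate | CC(C)[C@@H]1CC[C@@H](C)C[C@H]1O[S@](=O)c1ccc(C)cc1 | starting material
5 | (4-bromo-2-methoxy-6-methylphenyl)magnesium chloride | COc1cc(Br)cc(C)c1[Mg]Cl | intermediate
6 | (S)-5-bromo-1-methoxy-3-methyl-2-(p-tolylsulfinyl)benzene | Cc1ccc(cc1)[S@](=O)c1c(OC)cc(Br)cc1C | intermediate
7 | (E)-prop-1-enylboronic acid pinacol ester | C/C=C/B1OC(C)(C)C(C)(C)O1 | starting material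
8 | (S)-1-methoxy-3-methyl-5-[(E)-prop-1-enyl]-2-(p-tolylsulfinyl)benzene | Cc1ccc(cc1)[S@](=O)c1c(OC)cc(/C=C/C)cc1C | intermediate
9 | benzyllithium derived from 8 | Cc1ccc(cc1)[S@](=O)c1c(OC)cc(/C=C/C)cc1C[Li] | intermediate
10 | (S)-1-ethyl-3-methoxy-5-[(E)-prop-1-enyl]-2-(p-tolylsulfinyl)benzene | Cc1ccc(cc1)[S@](=O)c1c(OC)cc(/C=C/C)cc1CC | intermediate
11 | syringaldehyde | COc1cc(C=O)cc(OC)c1O | starting material
12 | 3,5-dimethoxy-4-(methoxymethoxy)benzaldehyde | COCOc1c(OC)cc(C=O)cc1OC | intermediate
13 | sulfinyl-chelated α-methylbenzyllithium derived from 10 | Cc1ccc(cc1)[S@](=O)c1c(OC)cc(/C=C/C)cc1[C@H](C)[Li] | intermediate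
14 | lithium (1S,2S)-1-[3,5-dimethoxy-4-(methoxymethoxy)phenyl]-2-{3-methoxy-5-[(E)-prop-1-enyl]-2-[(S)-p-tolylsulfinyl]phenyl}propan-1-olate | Cc1ccc(cc1)[S@](=O)c1c(OC)cc(/C=C/C)cc1[C@H](C)[C@H]([O-])c1cc(OC)c(OCOC)c(OC)c1.[Li+] | intermediate
15 | (2S,3S)-2-[3,5-dimethoxy-4-(methoxymethoxy)phenyl]-7-methoxy-3-methyl-5-[(E)-prop-1-enyl]-2,3-dihydrobenzofuran | C/C=C/c1cc(OC)c2c(c1)[C@H](C)[C@@H](c1cc(OC)c(OCOC)c(OC)c1)O2 | intermediate
16 | odoratisol A, (2S,3S)-2-(4-hydroxy-3,5-dimethoxyphenyl)-7-methoxy-3-methyl-5-[(E)-prop-1-enyl]-2,3-dihydrobenzofuran | C/C=C/c1cc(OC)c2c(c1)[C@H](C)[C@@H](c1cc(OC)c(O)c(OC)c1)O2 | target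

**Count and risks**
Total steps: 7. Longest linear sequence: 6 (steps 1, 2, 3, 4, 6, 7).

Steps most likely to fail:

1. Step 6.
   - Risk: the lithium alkoxide may attack the electron-rich ring A too slowly. Reversal of the addition would then take over, followed by decay of the regenerated carbanion (Truce–Smiles-type aryl migration, loss of facial control at C3 at higher temperature).
   - Fallback with known chemistry, from 10 and 12 back to 15: the addition is quenched at −78 °C. The anti sulfinyl alcohol F1 is separated from its carbinol epimer by chromatography. Sulfoxide–lithium exchange with t-BuLi (THF, −78 °C) gives the dilithio species F2. Iodine converts it to the iodo alcohol F3. A copper-catalysed intramolecular Ullmann etherification (CuI, 1,10-phenanthroline, Cs2CO3, toluene, 110 °C) then closes O1–C7a to give 15 with both stereocentres untouched.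

2. Step 2.
   - Risk: the doubly ortho-substituted aryl Grignard reagent may attack sulfur slowly. Exchange between the product sulfoxide and remaining Grignard reagent would then erode the configuration at sulfur, and conversion would stay incomplete.
   - Fallback, from 5 back to 6, reverses the order of the two S–C bonds. Compound 5 is trapped with SO2 (DABSO) to give the sulfinic acid F4. SOCl2 gives the sulfinyl chloride F5. Menthol/pyridine (using the menthol enantiomer that delivers R at sulfur), with crystallisation under HCl-mediated epimerisation at sulfur, gives the menthyl (R)-arenesulfinate F6. The unhindered p-TolMgBr then displaces mentholate with inversion to give 6.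

3. Step 7.
   - Risk: acid-induced ionisation of the C2–O1 bond may go beyond reversible epimerisation. Possible outcomes are capture of the benzylic cation by water, loss of the C3 proton towards a stilbene, or acid-induced oligomerisation at the propenyl group.
   - Fallback, from 11 back to 16, changes the protecting-group logic to a neutral, metal-catalysed release. Compound 11 is allylated (allyl bromide, K2CO3, DMF) to 4-allyloxy-3,5-dimethoxybenzaldehyde F7. This is taken through the conditions of step 6 with 10, via the lithium alkoxide F8, to the O-allyl ether of the target F9. Tsuji–Trost deallylation (Pd(PPh3)4 cat., morpholine, THF, rt) gives 16.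

**Further compounds**
F1 | step 6 | (1S,2S)-1-[3,5-dimethoxy-4-(methoxymethoxy)phenyl]-2-{3-methoxy-5-[(E)-prop-1-enyl]-2-[(S)-p-tolylsulfinyl]phenyl}propan-1-ol | Cc1ccc(cc1)[S@](=O)c1c(OC)cc(/C=C/C)cc1[C@H](C)[C@H](O)c1cc(OC)c(OCOC)c(OC)c1
F2 | step 6 | dilithio species (aryllithium at C7a, lithium alkoxide at C2) | [Li]c1c(OC)cc(/C=C/C)cc1[C@H](C)[C@H](O[Li])c1cc(OC)c(OCOC)c(OC)c1
F3 | step 6 | (1S,2S)-1-[3,5-dimethoxy-4-(methoxymethoxy)phenyl]-2-{2-iodo-3-methoxy-5-[(E)-prop-1-enyl]phenyl}propan-1-ol | C/C=C/c1cc(OC)c(I)c(c1)[C@H](C)[C@H](O)c1cc(OC)c(OCOC)c(OC)c1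
F4 | step 2 | 4-bromo-2-methoxy-6-methylbenzenesulfinic acid | COc1cc(Br)cc(C)c1S(=O)O
F5 | step 2 | 4-bromo-2-methoxy-6-methylbenzenesulfinyl chloride | COc1cc(Br)cc(C)c1S(=O)Cl
F6 | step 2 | menthyl (R)-4-bromo-2-methoxy-6-methylbenzenesulfinate (the SMILES omits the handedness of the menthyl group) | CC(C)C1CCC(C)CC1O[S@@](=O)c1c(C)cc(Br)cc1OC
F7 | step 7 | 4-allyloxy-3,5-dimethoxybenzaldehyde | C=CCOc1c(OC)cc(C=O)cc1OC
F8 | step 7 | lithium (1S,2S)-1-(4-allyloxy-3,5-dimethoxyphenyl)-2-{3-methoxy-5-[(E)-prop-1-enyl]-2-[(S)-p-tolylsulfinyl]phenyl}propan-1-olate | Cc1ccc(cc1)[S@](=O)c1c(OC)cc(/C=C/C)cc1[C@H](C)[C@H]([O-])c1cc(OC)c(OCC=C)c(OC)c1.[Li+]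
F9 | step 7 | (2S,3S)-2-(4-allyloxy-3,5-dimethoxyphenyl)-7-methoxy-3-methyl-5-[(E)-prop-1-enyl]-2,3-dihydrobenzofuran | C/C=C/c1cc(OC)c2c(c1)[C@H](C)[C@@H](c1cc(OC)c(OCC=C)c(OC)c1)O2
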